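**Strategy.** The route rests on the tetrahydropyran ring (O1, C2–C6: C2 carries the CH2 link to the dibenzoxepine, C3 the methyl group and the enol-ether oxygen, C5 the oxetane oxygen, C6 the CMe2 carbon). Its C2–O1–C6 unit and its C3–C4–C5 unit are joined through both C–C bonds, C2–C3 and C5–C6, in one (4+3) cycloaddition of 3-methylfuran with an alkoxy-substituted 2-silyloxyallyl cation, generated from the silyl enol ether of a mixed ketal of enantiopure 1-phenylethanol. The furan oxygen becomes O1; furan C3 and C4 become the CMe2 carbon and the CH2 link. Bridge cleavage, aldol union with a dibenzoxepinone, cyclodehydration, oxygen transposition from C4 to C5 and oxetane closure follow.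

Key step: step 3

Remark (assumption): the 1-phenylethyl group is taken to direct the furan to the cation face opposite its phenyl ring; the 1-phenylethanol antipode that leads to the (1R,2S,5R) adduct 7 is the one used.

Step 1
Reactants: 1 3,3-dimethoxybutan-2-one; 2 1-phenylethanol (the antipode that gives 7 in step 3)
Product: 3 mixed ketal 3-methoxy-3-(1-phenylethoxy)butan-2-one (both epimers at the ketal carbon)
Conditions: camphorsulfonic acid (cat.), 1 in excess, cyclohexane, 60 °C, 5 Å sieves (removal of MeOH)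
Reagents that add atoms: none
Why: Acid-catalysed transketalisation should exchange one methoxy group for the chiral alkoxy group, and the new ketal centre need not be controlled because it becomes planar in step 3.

Step 2
Reactants: 3 mixed ketal
Product: 4 triethylsilyl enol ether of 3
Conditions: LiN(iPr)2, THF, −78 °C; Et3SiCl; Et3N, aq. NaHCO3
Reagents that add atoms: chlorotriethylsilane, CC[Si](CC)(CC)Cl
Why: Kinetic deprotonation at the only enolisable carbon (the acetyl methyl) and O-silylation of the enolate should give the silyl enol ether.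

Step 3
Reactants: 4 silyl enol ether; 5 3-methylfuran
Product: 7 (1R,2S,5R)-2,6-dimethyl-2-(1-phenylethoxy)-8-oxabicyclo[3.2.1]oct-6-en-3-one, via oxyallyl cation 6 (not isolated)
Conditions: Me3SiOTf (0.1 equiv), 5 (3 equiv), CH2Cl2, −95 to −78 °C; aq. NaHCO3
Reagents that add atoms: none
Why: Me3SiOTf ionises the mixed ketal of 4 (loss of Me3SiOMe) to the 2-silyloxyallyl cation 6, which adds across C2 and C5 of the furan in a (4+3) cycloaddition that is probably stepwise (furan C2 to the CH2 terminus, then attack of the resulting silyl enol ether on the furylium ion), the silyl group being passed on as Et3SiOTf to carry the chain. The closest known reaction type is the Lewis-acid-catalysed (4+3) cycloaddition of furans with alkoxy-substituted silyloxyallyl cations made from silyl enol ethers of α-keto acetals. Two rings close in the one operation, the cycloheptenone carbocycle and the oxygen-bridged tetrahydropyranone, both by intermolecular cycloaddition through a compact (boat-like) transition state in which the second C–C bond forms as a seven-membered closure onto the furylium carbon. The ring-fusion carbons (future tetrahydropyran C2 and C6) come out cis because the furan is attacked on one face at both ends; the quaternary C3 is set by the cation geometry (alkoxy group syn to the silyloxy group, methyl inside) combined with the compact transition state, which puts the alkoxy group equatorial and cis to the bridge; the absolute sense comes from the 1-phenylethyl group, whose phenyl ring covers one face of the cation. The step needs head-to-tail regioselectivity, which the substrate should secure because the more nucleophilic furan C2 (next to the methyl group) bonds to the unsubstituted terminus (future C5) while the crowded tertiary terminus (future C3) bonds to the unhindered furan C5; the minor facial isomer is a diastereomer and can be removed.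

Step 4
Reactants: 7 bicyclic ketone
Product: 8 (1R,4S,5R)-4,7-dimethyl-4-(1-phenylethoxy)-8-oxabicyclo[3.2.1]octa-2,6-dien-3-yl trifluoromethanesulfonate
Conditions: KN(SiMe3)2, THF, −78 °C; PhNTf2, −78 to 0 °C
Reagents that add atoms: N-phenylbis(trifluoromethanesulfonimide), O=S(=O)(N(c1ccccc1)S(=O)(=O)C(F)(F)F)C(F)(F)F
Why: Only the CH2 group (future C5) carries α-hydrogens, so the enolate forms regiospecifically and O-triflation (enol triflate formation) turns the C4 carbonyl into an ozone-inert alkene equivalent.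

Step 5
Reactants: 8 dienyl triflate
Product: 9 (2S,3S,6R)-6-acetyl-2-formyl-3-methyl-3-(1-phenylethoxy)-3,6-dihydro-2H-pyran-4-yl trifluoromethanesulfonate
Conditions: O3, CH2Cl2/MeOH, −78 °C; Me2S, −78 °C to rt; used crude
Reagents that add atoms: ozone, [O-][O+]=O
Why: Ozonolysis with reductive work-up should cleave only the strained, electron-rich trisubstituted bridge alkene (the vinyl triflate and the arene are electron-poor), and the cis relation of C2 and C6 is inherited from the bridge.

Step 6
Reactants: 10 2-(2-bromo-4-methoxyphenyl)acetic acid; 11 3-methoxyphenol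
Product: 12 2-[4-methoxy-2-(3-methoxyphenoxy)phenyl]acetic acid
Conditions: CuI (10 mol %), N,N-dimethylglycine (30 mol %), K2CO3, DMF, 100 °C; aq. HCl
Reagents that add atoms: none
Why: Ullmann diaryl ether coupling of the aryl bromide, assisted by the neighbouring carboxylate, should give the diaryl ether.

Step 7
Reactants: 12 diaryl ether acid
Product: 13 3,7-dimethoxydibenzo[b,f]oxepin-10(11H)-one
Conditions: P2O5 in MeSO3H (1:10 w/w), 40 °C
Reagents that add atoms: none
Why: Intramolecular Friedel–Crafts acylation should close the seven-membered ring at the position ortho to the ether oxygen and para to the methoxy group of ring B, the only unhindered activated site within reach.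

Step 8
Reactants: 13 dimethoxy ketone
Product: 14 2-bromo-3,7-dimethoxydibenzo[b,f]oxepin-10(11H)-one
Conditions: N-bromosuccinimide (1.0 equiv), MeCN, 0 °C
Reagents that add atoms: N-bromosuccinimide, O=C1CCC(=O)N1Br
Why: Electrophilic aromatic bromination should take place on ring A at the site ortho to the methoxy and para to the aryloxy group, because ring B is deactivated by the conjugated carbonyl and the neutral polar medium disfavours α-bromination.

Step 9
Reactants: 14 bromo dimethoxy ketone
Product: 15 2-bromo-3,7-dihydroxydibenzo[b,f]oxepin-10(11H)-one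
Conditions: BBr3, CH2Cl2, −78 to 0 °C; H2O
Reagents that add atoms: none
Why: Lewis-acid demethylation of the two aryl methyl ethers should leave the diaryl ether and the ketone untouched.

Step 10
Reactants: 15 bisphenol
Product: 16 2-bromo-3,7-bis(triisopropylsilyloxy)dibenzo[b,f]oxepin-10(11H)-one
Conditions: iPr3SiCl, imidazole, DMF, 40 °C
Reagents that add atoms: chlorotriisopropylsilane, CC(C)[Si](Cl)(C(C)C)C(C)C
Why: Silylation of both phenols gives ethers that withstand base, acid, Grignard reagent and borane and are removed by fluoride at the end, and these conditions do not silylate the ketone.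

Step 11
Reactants: 16 bis(silyloxy) ketone; 9 keto aldehyde
Product: 19 enone (11-alkylidene ketone, E/Z mixture), via lithium aldolate 17 (not isolated), via mesylate 18 (not isolated)
Conditions: 16, LiN(SiMe3)2, THF, −78 °C; 9, −78 °C; then MsCl, Et3N, −78 to 0 °C
Reagents that add atoms: none
Why: Aldol condensation: the benzylic lithium enolate of 16 should add to the aldehyde far faster than to the methyl ketone, and mesylation with E1cB elimination gives the enone, whose new centres are lost.

Step 12
Reactants: 19 enone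
Product: 20 saturated ketone (both epimers at C11 of the oxepinone)
Conditions: [(Ph3P)CuH]6, benzene, H2O (2 equiv), rt; aq. NH4Cl
Reagents that add atoms: none
Why: Conjugate reduction by the copper hydride is chemoselective for the enone over the methyl ketone, vinyl triflate and aryl bromide, and the new centre becomes sp2 in step 13.

Step 13
Reactants: 20 saturated ketone
Product: 23 cyclic enol ether (ring D closed), via tertiary alcohol 21 (not isolated), via hemiketal 22 (not isolated)
Conditions: CF3CO2H, anisole, CH2Cl2, 0 °C; then pyridinium p-toluenesulfonate (cat.), 4 Å sieves, toluene, 70 °C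
Reagents that add atoms: none
Why: Acidolysis of the secondary benzylic ether (the cation is trapped by anisole, while ionisation at C3 is disfavoured by the adjacent vinyl triflate), 6-exo hemiketalisation and dehydration should give the conjugated enol ether, with the cis ring fusion dictated by the cis C2/C3 substituents set in step 3.

Step 14
Reactants: 23 methyl ketone
Product: 24 tertiary alcohol (C6–CMe2OH)
Conditions: MeMgBr, THF, −78 °C; aq. NH4Cl
Reagents that add atoms: methylmagnesium bromide, C[Mg]Br
Why: Grignard addition to the chelating α-alkoxy methyl ketone, now the only carbonyl group, gives the dimethyl carbinol without a new stereocentre.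

Step 15
Reactants: 24 vinyl triflate
Product: 25 alkene (C4=C5)
Conditions: Pd(OAc)2 (5 mol %), PPh3 (10 mol %), HCO2H, Bu3N, DMF, 60 °C
Reagents that add atoms: none
Why: Palladium-catalysed formate reduction of the vinyl triflate: zerovalent palladium with PPh3 should insert into the vinyl C–OTf bond much faster than into the hindered, electron-rich aryl bromide.

Step 16
Reactants: 25 alkene
Product: 26 diol (C5–OH trans to the C6 substituent)
Conditions: BH3·THF, THF, 0 °C to rt; then H2O2, aq. NaHCO3
Reagents that add atoms: hydrogen peroxide, OO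
Why: Hydroboration–oxidation should place boron on C5 (away from the quaternary C3) and on the convex face, opposite the C6 substituent and the cis-fused ring D, which sets C5–OH trans to the CMe2OH group, while the tetrasubstituted enol ether reacts much more slowly.

Step 17
Reactants: 26 diol
Product: 28 oxetane (aryl bromide), via mesylate 27 (not isolated)
Conditions: MsCl, Et3N, CH2Cl2, 0 °C; then NaH, THF, 0 to 45 °C
Reagents that add atoms: none
Why: Only the secondary hydroxyl is mesylated, and intramolecular Williamson etherification (4-exo-tet SN2 by the tertiary alkoxide with inversion at C5) should give the cis-fused oxetane and set the last stereocentre.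

Step 18
Reactants: 28 aryl bromide
Product: 29 bis(triisopropylsilyl) ether of the target
Conditions: tributyl(3-methylbut-2-en-1-yl)stannane, Pd(PPh3)4 (5 mol %), DMF, 90 °C
Reagents that add atoms: tributyl(3-methylbut-2-en-1-yl)stannane, CC(C)=CC[Sn](CCCC)(CCCC)CCCC
Why: Stille coupling installs the prenyl group at the brominated carbon under neutral conditions that the oxetane and the enol ether tolerate.

Step 19
Reactants: 29 bis(silyl ether)
Product: 30 CNP0102779.1 (target)
Conditions: Bu4NF, THF, 0 °C; aq. NH4Cl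
Reagents that add atoms: none
Why: Fluoride desilylation frees both phenols without acid, so the oxetane, enol ether and prenyl group survive.

**Compound list**

1 | 3,3-dimethoxybutan-2-one | CC(=O)C(C)(OC)OC | starting material
2 | 1-phenylethanol (one antipode; 1-phenylethyl stereochemistry not shown here or in the compounds made from it) | CC(O)c1ccccc1 | starting material
3 | 3-methoxy-3-(1-phenylethoxy)butan-2-one (both epimers at the ketal carbon) | CC(=O)C(C)(OC)OC(C)c1ccccc1 | intermediate
4 | triethyl{[3-methoxy-3-(1-phenylethoxy)but-1-en-2-yl]oxy}silane | C=C(O[Si](CC)(CC)CC)C(C)(OC)OC(C)c1ccccc1 | intermediate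
5 | 3-methylfuran | Cc1ccoc1 | starting material
6 | 1-methyl-1-(1-phenylethoxy)-2-(triethylsilyloxy)allyl cation, triflate salt | C=C(O[Si](CC)(CC)CC)C(C)=[O+]C(C)c1ccccc1.[O-]S(=O)(=O)C(F)(F)F | intermediate
7 | (1R,2S,5R)-2,6-dimethyl-2-(1-phenylethoxy)-8-oxabicyclo[3.2.1]oct-6-en-3-one | C1[C@H]2O[C@@H](C(C)=1)CC(=O)[C@@]2(C)OC(C)c1ccccc1 | intermediate
8 | (1R,4S,5R)-4,7-dimethyl-4-(1-phenylethoxy)-8-oxabicyclo[3.2.1]octa-2,6-dien-3-yl trifluoromethanesulfonate | C1[C@H]2O[C@@H](C(C)=1)C=C(OS(=O)(=O)C(F)(F)F)[C@@]2(C)OC(C)c1ccccc1 | intermediate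
9 | (2S,3S,6R)-6-acetyl-2-formyl-3-methyl-3-(1-phenylethoxy)-3,6-dihydro-2H-pyran-4-yl trifluoromethanesulfonate | O=C[C@H]1O[C@@H](C(C)=O)C=C(OS(=O)(=O)C(F)(F)F)[C@@]1(C)OC(C)c1ccccc1 | intermediate
10 | 2-(2-bromo-4-methoxyphenyl)acetic acid | COc1ccc(CC(=O)O)c(Br)c1 | starting material
11 | 3-methoxyphenol | COc1cccc(O)c1 | starting material
12 | 2-[4-methoxy-2-(3-methoxyphenoxy)phenyl]acetic acid | COc1ccc(CC(=O)O)c(Oc2cccc(OC)c2)c1 | intermediate
13 | 3,7-dimethoxydibenzo[b,f]oxepin-10(11H)-one | COc1cc2Oc3cc(OC)ccc3C(=O)Cc2cc1 | intermediate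
14 | 2-bromo-3,7-dimethoxydibenzo[b,f]oxepin-10(11H)-one | COc1cc2Oc3cc(OC)ccc3C(=O)Cc2cc1Br | intermediate
15 | 2-bromo-3,7-dihydroxydibenzo[b,f]oxepin-10(11H)-one | Oc1cc2Oc3cc(O)ccc3C(=O)Cc2cc1Br | intermediate
16 | 2-bromo-3,7-bis(triisopropylsilyloxy)dibenzo[b,f]oxepin-10(11H)-one | Brc1cc2c(cc1O[Si](C(C)C)(C(C)C)C(C)C)Oc1cc(O[Si](C(C)C)(C(C)C)C(C)C)ccc1C(=O)C2 | intermediate
17 | lithium aldolate: lithium alkoxide of 16 joined at C11 to the carbinol carbon formed from the formyl group of 9 (dihydropyran unit configured as in 9; mixture at the two new centres) | Brc1cc2c(cc1O[Si](C(C)C)(C(C)C)C(C)C)Oc1cc(O[Si](C(C)C)(C(C)C)C(C)C)ccc1C(=O)C2C([O-])[C@H]1O[C@@H](C(C)=O)C=C(OS(=O)(=O)C(F)(F)F)[C@@]1(C)OC(C)c1ccccc1.[Li+] | intermediate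
18 | methanesulfonate of the aldol adduct 17 | Brc1cc2c(cc1O[Si](C(C)C)(C(C)C)C(C)C)Oc1cc(O[Si](C(C)C)(C(C)C)C(C)C)ccc1C(=O)C2C(OS(C)(=O)=O)[C@H]1O[C@@H](C(C)=O)C=C(OS(=O)(=O)C(F)(F)F)[C@@]1(C)OC(C)c1ccccc1 | intermediate
19 | enone: 2-bromo-11-{[(2R,3S,6R)-6-acetyl-3-methyl-3-(1-phenylethoxy)-4-(trifluoromethanesulfonyloxy)-3,6-dihydro-2H-pyran-2-yl]methylidene}-3,7-bis(triisopropylsilyloxy)dibenzo[b,f]oxepin-10(11H)-one (E/Z mixture) | Brc1cc2c(cc1O[Si](C(C)C)(C(C)C)C(C)C)Oc1cc(O[Si](C(C)C)(C(C)C)C(C)C)ccc1C(=O)C2=C[C@H]1O[C@@H](C(C)=O)C=C(OS(=O)(=O)C(F)(F)F)[C@@]1(C)OC(C)c1ccccc1 | intermediate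
20 | saturated ketone: the 11-[(dihydropyran-2-yl)methyl] analogue of 19 (both epimers at C11) | Brc1cc2c(cc1O[Si](C(C)C)(C(C)C)C(C)C)Oc1cc(O[Si](C(C)C)(C(C)C)C(C)C)ccc1C(=O)C2C[C@H]1O[C@@H](C(C)=O)C=C(OS(=O)(=O)C(F)(F)F)[C@@]1(C)OC(C)c1ccccc1 | intermediate
21 | tertiary alcohol: 20 without the 1-phenylethyl group | Brc1cc2c(cc1O[Si](C(C)C)(C(C)C)C(C)C)Oc1cc(O[Si](C(C)C)(C(C)C)C(C)C)ccc1C(=O)C2C[C@H]1O[C@@H](C(C)=O)C=C(OS(=O)(=O)C(F)(F)F)[C@@]1(C)O | intermediate
22 | cyclic hemiketal of 21 (tertiary oxygen on the oxepinone carbonyl carbon; ring D closed, cis-fused) | Brc1cc2c(cc1O[Si](C(C)C)(C(C)C)C(C)C)Oc1cc(O[Si](C(C)C)(C(C)C)C(C)C)ccc1C1(O)C2C[C@H]2O[C@@H](C(C)=O)C=C(OS(=O)(=O)C(F)(F)F)[C@@]2(C)O1 | intermediate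
23 | cyclic enol ether: dibenzoxepine fused through its C10=C11 bond to the 4H-pyran ring D, which is cis-fused to the dihydropyran bearing 6-acetyl, 3-methyl and 4-triflyloxy groups (stereocentres as in 9) | Brc1cc2c(cc1O[Si](C(C)C)(C(C)C)C(C)C)Oc1cc(O[Si](C(C)C)(C(C)C)C(C)C)ccc1C1=C2C[C@H]2O[C@@H](C(C)=O)C=C(OS(=O)(=O)C(F)(F)F)[C@@]2(C)O1 | intermediate
24 | tertiary alcohol: 23 with the acetyl group converted to C(CH3)2OH | Brc1cc2c(cc1O[Si](C(C)C)(C(C)C)C(C)C)Oc1cc(O[Si](C(C)C)(C(C)C)C(C)C)ccc1C1=C2C[C@H]2O[C@@H](C(C)(C)O)C=C(OS(=O)(=O)C(F)(F)F)[C@@]2(C)O1 | intermediate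
25 | alkene: 24 with the triflyloxy group replaced by hydrogen (C4=C5 alkene) | Brc1cc2c(cc1O[Si](C(C)C)(C(C)C)C(C)C)Oc1cc(O[Si](C(C)C)(C(C)C)C(C)C)ccc1C1=C2C[C@H]2O[C@@H](C(C)(C)O)C=C[C@@]2(C)O1 | intermediate
26 | diol: tetrahydropyran (2R,3R,5R,6R) with C5–OH trans to the C6–C(CH3)2OH group | Brc1cc2c(cc1O[Si](C(C)C)(C(C)C)C(C)C)Oc1cc(O[Si](C(C)C)(C(C)C)C(C)C)ccc1C1=C2C[C@H]2O[C@@H](C(C)(C)O)[C@@H](C[C@@]2(C)O1)O | intermediate
27 | C5 methanesulfonate of 26 | Brc1cc2c(cc1O[Si](C(C)C)(C(C)C)C(C)C)Oc1cc(O[Si](C(C)C)(C(C)C)C(C)C)ccc1C1=C2C[C@H]2O[C@@H](C(C)(C)O)[C@@H](C[C@@]2(C)O1)OS(C)(=O)=O | intermediate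
28 | oxetane: bromo analogue of the target as its bis(triisopropylsilyl) ether (tetrahydropyran 2R,3R,5S,6R) | Brc1cc2c(cc1O[Si](C(C)C)(C(C)C)C(C)C)Oc1cc(O[Si](C(C)C)(C(C)C)C(C)C)ccc1C1=C2C[C@H]2O[C@@H]3[C@H](C[C@@]2(C)O1)OC3(C)C | intermediate
29 | bis(triisopropylsilyl) ether of the target | CC(C)=CCc1cc2c(cc1O[Si](C(C)C)(C(C)C)C(C)C)Oc1cc(O[Si](C(C)C)(C(C)C)C(C)C)ccc1C1=C2C[C@H]2O[C@@H]3[C@H](C[C@@]2(C)O1)OC3(C)C | intermediate
30 | CNP0102779.1 (tetrahydropyran C2 R, C3 R, C5 S, C6 R; all four ring substituents cis) | CC(C)=CCc1cc2c(cc1O)Oc1cc(O)ccc1C1=C2C[C@H]2O[C@@H]3[C@H](C[C@@]2(C)O1)OC3(C)C | target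

**Total steps:** 19. **Longest linear sequence:** 14 (steps 1–5 and 11–19; the aromatic branch, steps 6–10 and 11–19, is equally long).

**Steps most likely to fail**

Step 3. The unsymmetrical furan may add head-to-head (methyl-bearing furan carbon bonding to the quaternary terminus) or be alkylated without ring closure, so that regio- and facial control are lost together. Fallback: the cycloaddition is run with furan itself under the same conditions, for which no regiochemical question exists, and the methyl group is added afterwards. Compound 4 gives the des-methyl cycloadduct F1. Enol triflate formation as in step 4 gives the des-methyl dienyl triflate F2, and ozonolysis as in step 5 gives the dialdehyde F3. MeTi(OiPr)3 (THF, −78 °C) should add only to the less hindered formyl group on C6, since the one on C2 is shielded by the quaternary C3, to give the hydroxy aldehyde F4. Oxidation of the secondary alcohol with the periodinane DMP gives 9. The fallback sets out from 4 and returns to the route at 9.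

Step 17. The tertiary alkoxide of mesylate 27 may fragment (Grob fragmentation: loss of acetone and formation of the C5=C6 enol ether) or the mesylate may eliminate faster than the 4-exo displacement occurs. Fallback: the diol is cyclised without an alkoxide. Mitsunobu-type cyclodehydration of 26 (PPh3, diisopropyl azodicarboxylate, toluene, 0 to 60 °C) activates the less hindered secondary hydroxyl as the alkoxyphosphonium ion F5, which the neutral tertiary hydroxyl displaces with inversion to give 28 directly. The fallback sets out from 26 and returns at 28.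

Step 16. Boron may be delivered to C4 instead of C5, to the lower face through the borate of the tertiary alcohol, or to the enol ether. Fallback: the regiochemistry is fixed by a silicon tether and the configuration is then corrected by inversion. Compound 25 is silylated at the tertiary hydroxyl (HMe2SiCl, Et3N) to the hydridosilyl ether F6. Intramolecular hydrosilylation (Pt2[(CH2=CHSiMe2)2O]3 cat., toluene, 60 °C, 5-exo) gives the oxasilolane F7 with silicon on C5 on the face of the tether, and Tamao oxidation (H2O2, KF, KHCO3) gives the cis diol F8. Mitsunobu inversion with 4-nitrobenzoic acid (PPh3, diisopropyl azodicarboxylate) gives the inverted 4-nitrobenzoate F9, and methanolysis (K2CO3, MeOH, 0 °C) gives 26. The fallback sets out from 25 and returns at 26.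

Further compounds

F1 | step 3 | des-methyl cycloadduct: 7 lacking the C6 methyl group, (1R,2S,5R)-2-methyl-2-(1-phenylethoxy)-8-oxabicyclo[3.2.1]oct-6-en-3-one | C1[C@H]2O[C@@H](C=1)CC(=O)[C@@]2(C)OC(C)c1ccccc1
F2 | step 3 | des-methyl dienyl triflate: 8 lacking the C7 methyl group (same configuration) | C1[C@H]2O[C@@H](C=1)C=C(OS(=O)(=O)C(F)(F)F)[C@@]2(C)OC(C)c1ccccc1
F3 | step 3 | dialdehyde: 9 with a formyl group in place of the acetyl group (same configuration) | O=C[C@H]1O[C@@H](C=O)C=C(OS(=O)(=O)C(F)(F)F)[C@@]1(C)OC(C)c1ccccc1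
F4 | step 3 | hydroxy aldehyde: 9 with a 1-hydroxyethyl group in place of the acetyl group (both carbinol epimers) | O=C[C@H]1O[C@@H](C(C)O)C=C(OS(=O)(=O)C(F)(F)F)[C@@]1(C)OC(C)c1ccccc1
F5 | step 17 | alkoxyphosphonium ion: 26 with its C5 oxygen bound to triphenylphosphonium | Brc1cc2c(cc1O[Si](C(C)C)(C(C)C)C(C)C)Oc1cc(O[Si](C(C)C)(C(C)C)C(C)C)ccc1C1=C2C[C@H]2O[C@@H](C(C)(C)O)[C@@H](C[C@@]2(C)O1)O[P+](c1ccccc1)(c1ccccc1)c1ccccc1
F6 | step 16 | hydridosilyl ether: dimethylsilyl ether of the tertiary alcohol of 25 | Brc1cc2c(cc1O[Si](C(C)C)(C(C)C)C(C)C)Oc1cc(O[Si](C(C)C)(C(C)C)C(C)C)ccc1C1=C2C[C@H]2O[C@@H](C(C)(C)O[SiH](C)C)C=C[C@@]2(C)O1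
F7 | step 16 | oxasilolane: five-membered C5–Si(CH3)2–O–C(CH3)2 ring cis-fused at C5–C6 | Brc1cc2c(cc1O[Si](C(C)C)(C(C)C)C(C)C)Oc1cc(O[Si](C(C)C)(C(C)C)C(C)C)ccc1C1=C2C[C@H]2O[C@@H]3[C@H](C[C@@]2(C)O1)[Si](C)(C)OC3(C)C
F8 | step 16 | cis diol: C5 epimer of 26 (C5–OH cis to the C6 substituent) | Brc1cc2c(cc1O[Si](C(C)C)(C(C)C)C(C)C)Oc1cc(O[Si](C(C)C)(C(C)C)C(C)C)ccc1C1=C2C[C@H]2O[C@@H](C(C)(C)O)[C@H](C[C@@]2(C)O1)O
F9 | step 16 | inverted 4-nitrobenzoate: C5 4-nitrobenzoate of 26 | Brc1cc2c(cc1O[Si](C(C)C)(C(C)C)C(C)C)Oc1cc(O[Si](C(C)C)(C(C)C)C(C)C)ccc1C1=C2C[C@H]2O[C@@H](C(C)(C)O)[C@@H](C[C@@]2(C)O1)OC(=O)c1ccc(cc1)[N+](=O)[O-]
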